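Over 4.0 d this flask passes solid substrate through solution into target, so we stop counting in days and count in amount made.

solid substrate 2.0 M; gas 200 mM (held); time 4.0 d

- amount of target and solid product together at 4.0 d, in percent of the solid substrate charged
- concentration of dissolved substrate in solution at 50 h, in percent of saturation
- the change that raises the amount of target and solid product together at 4.0 d, in percent of the solid substrate charged most ("none" if none brings more than 2 percentage points) (epsilon / eta / gamma / zeta / none)
- amount of target and solid product together at 4.0 d, in percent of the solid substrate charged, after eta

- for target the solid product is counted in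
- as a solid, counted per litre of solution: solid substrate, solid product
- at the start none of reagent is dissolved
- at the start none of the solid substrate is in solution
- dissolved substrate means what is dissolved; the solid is not counted in it
- run time (flask): 4.0 d

- epsilon: doubling the solubility in step 3, all else as stated
- eta: doubling the dissolution coefficient of step 1, all else as stated
- gamma: doubling the dissolution coefficient of step 3, all else as stated
- zeta: doubling the saturation concentration of gas, all else as stated

The dissolved substrate enters from the solid at 2.7 × 10⁻⁵ s⁻¹ times its distance from 0.74 M, the reagent enters from the gas at 1.3 × 10⁻⁴ s⁻¹ times its distance from 200 mM, and they react with 6.3 × 10⁻⁵ M⁻¹ s⁻¹. Setting both feeds equal to the making gives a quasi-steady rate 5.39 × 10⁻⁶ M s⁻¹, with c(dissolved substrate) at 0.540 M, which is 73.0% of saturation.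

Target goes to the isomer of the product with forward constant 4.7 × 10⁻⁶ s⁻¹. Dividing that loss by the making removes time: each unit made loses c(target)/L to the isomer of the product, less the back reaction, where L, the break-even target level, is the making rate over the forward constant, 1.15 M.

From above, we take that rate held for the whole of 4.0 d, which makes 1.86 M. From below, we reckon the solid to last until the amount made reaches the charge less the dissolved stock, 1.46 M, and at our rate that takes about 3.13 d, earlier than 4.0 d, so we take that amount as our floor. With no back reaction, the lower amount gives 41.3%. With the back reaction, the higher amount gives 55.6%. L stands above 0.91 M, so we reckon that target nears its solubility late in the run, and we expect a small gain from eta.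

Doubling csat gives a making rate of 8.73 × 10⁻⁶ M s⁻¹ and a smaller dissolved stock. Doubling cs3 swells that stock, so we choose zeta.

The forecast, with 51%, 73%, zeta and 51.1%, lies inside our bracket and holds that “crystallisation is already fast compared with the other steps”.

The flask gives 50.9%, 72.9%, zeta with a gain of 8.3 percentage points (epsilon 3.6 points, gamma 2.3 points, eta 0.061 points), and 51.0%.

    solid product ⇌ target, rate k1*(cs1 - [target]) while solid is left; crystals form when [target] > cs1 (cs1 = 0.91 M, k1 = 1.7 × 10⁻⁴ s⁻¹)
    target ⇌ isomer of the product (K2 = 1.7, k2 = 4.7 × 10⁻⁶ s⁻¹)
    solid substrate ⇌ dissolved substrate, rate k3*(cs3 - [dissolved substrate]) while solid is left; crystals form when [dissolved substrate] > cs3 (cs3 = 0.74 M, k3 = 2.7 × 10⁻⁵ s⁻¹)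
    gas ⇌ reagent, rate k4*(csat - [reagent]) (k4 = 1.3 × 10⁻⁴ s⁻¹, csat = 200 mM)
    dissolved substrate + reagent → target (k5 = 6.3 × 10⁻⁵ M⁻¹ s⁻¹)

Without the loss of target to the isomer of the product, this flask gives 83.8% rather than 50.9%. That figure is the amount made, and L turns it into 51.6% of the charge as target. The neighbour flask left until 2.5 d has made 51.4%, for which L gives 36.3%, and its target stands at 36.2%.

Its constants were set for the occasion; the result is computed.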